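C23H28O6 target ⇒ cis-fused α-methylene-γ-lactone on the dihydrobenzofuran. The enal carbon is the lactone carbonyl (Weinreb amide, then Cp2Zr(H)Cl), the C3 isovalerate oxygen is the lactone oxygen, and the (S)-senecioate side chain comes from a C5 acetyl group (CBS reduction, esterification).
Structural feature used: with C5 as acetyl, C3–H2 of the dihydrofuran ring (ring B) is the only benzylic C–H. The carboxyl carbon of a C2 propenoic acid chain lies three atoms from C3 (C3, C2, Cα, CO2H), so its oxygen reaches C3 only on the face where C2 holds it.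
Key disconnection: the C3–O bond, made by anodic two-electron C–H oxidation and carboxylate capture, which closes lactone ring C cis on ring B.
Acid ⇒ (S)-tremetone (oxidation of the isopropenyl methyl group) ⇒ 3-bromo-4-hydroxyacetophenone + isoprene (enantioselective Pd heteroannulation; forms C3–C3a and O1–C2, sets C2).
Ring order: ring A (benzene) is bought, ring B closes in step 1, ring C closes in step 4 and is opened again in step 5.
Key step: step 4

Reading of the target: C2 is (R) and C3 is (R), with the two substituents cis on ring B; the side-chain carbinol carbon is (S). C2 is spatially unchanged from step 1 on, and its descriptor changes from S to R when C3 gains oxygen.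
Assumption: in step 1 the ligand antipode that gives the (S)-configured ring is used. The product is known in both enantiomeric forms, so sign of rotation and chiral HPLC settle the choice before the route goes on.

Step 1
Reactants: 1 1-(3-bromo-4-hydroxyphenyl)ethan-1-one; 2 isoprene (2-methylbuta-1,3-diene)
Product: 3 (S)-tremetone [1-[(2S)-2-(prop-1-en-2-yl)-2,3-dihydro-1-benzofuran-5-yl]ethan-1-one]
Conditions: Pd2(dba)3·CHCl3 (2.5 mol %), TY-Phos (chiral tert-butanesulfinamide monophosphine, 10 mol %), K2CO3 (2 equiv), 2 (4 equiv), toluene, 80 °C, sealed tube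
Reagents that add atoms: none
Why: Larock-type heteroannulation (Heck insertion of the aryl–Pd bond at the unsubstituted vinyl terminus of isoprene, then Tsuji–Trost closure of the phenoxide on the inner terminus of the 2-methyl-π-allyl complex) is an established enantioselective reaction of o-bromophenols with 1,3-dienes, and the chiral ligand fixes C2 in the C–O bond-forming event.

Step 2
Reactants: 3 (S)-tremetone
Product: 4 1-[(2S)-2-(3-hydroxyprop-1-en-2-yl)-2,3-dihydro-1-benzofuran-5-yl]ethan-1-one
Conditions: SeO2 (0.5 equiv), t-BuOOH (3 equiv, decane solution), CH2Cl2, rt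
Reagents that add atoms: selenium dioxide O=[Se]=O (hands over the oxygen); tert-butyl hydroperoxide CC(C)(C)OO (restores it, net oxygen source)
Why: SeO2/t-BuOOH allylic hydroxylation (ene reaction, then [2,3]-sigmatropic shift) takes the only allylic methyl group at room temperature, where the Riley oxidation of the aryl methyl ketone does not yet run, C2 is not touched, and over-oxidised material is carried along because step 3 brings it to the same acid.

Step 3
Reactants: 4 1-[(2S)-2-(3-hydroxyprop-1-en-2-yl)-2,3-dihydro-1-benzofuran-5-yl]ethan-1-one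
Product: 6 2-[(2S)-5-acetyl-2,3-dihydro-1-benzofuran-2-yl]prop-2-enoic acid, via enal 5 (not isolated)
Conditions: TEMPO (2,2,6,6-tetramethylpiperidin-1-oxyl, 10 mol %), NaClO2 (2 equiv), NaOCl (3 mol %), MeCN/aq. NaH2PO4–Na2HPO4 buffer (pH 6.7), 35 °C
Reagents that add atoms: sodium chlorite [Na+].[O-]Cl=O
Why: An Anelli-type alcohol oxidation coupled to a Pinnick-type aldehyde oxidation, in which the oxoammonium salt makes the enal, chlorite takes it to the acid, and the hypochlorite released re-oxidises TEMPO instead of chlorinating arene or alkene, while C2 carries no hydrogen α to a carbonyl and keeps its configuration.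

Step 4
Reactants: 6 2-[(2S)-5-acetyl-2,3-dihydro-1-benzofuran-2-yl]prop-2-enoic acid
Product: 7 (3aR,8bR)-7-acetyl-3-methylidene-3a,8b-dihydrofuro[3,2-b][1]benzofuran-2(3H)-one
Conditions: undivided cell, graphite-felt anode, Pt cathode, constant current (about 3 mA cm−2, 2.2 F mol−1), nBu4NPF6 (0.1 M), 2,4,6-collidine (1.5 equiv), CH2Cl2/(CF3)2CHOH 4:1, 0.02 M in 6, 0 °C, no mediator
Reagents that add atoms: none
Why: Either primary anodic event (oxidation of the aryl ether π system followed by collidine-assisted loss of a C3 proton, or oxidation of the carboxylate followed by 1,5-hydrogen transfer from C3 to the carboxyl radical) ends at the same C3 benzylic radical, which is oxidised at once to a C3 cation stabilised by O1 through C7a and C3a, while protons are reduced to H2 at the Pt cathode. The closest known reaction type is the anodic (or K2S2O8-driven) dehydrogenative benzylic C–H lactonisation of 4-arylbutanoic and 2-alkylbenzoic acids; direct electrolysis in (CF3)2CHOH is preferred to a quinone mediator because the C5 acetyl group puts the arene beyond the reach of a ground-state quinone, and quinone hydride abstraction is the classical way to aromatise dihydrobenzofurans. Ring C closes by 5-exo-trig attack of the carboxylate oxygen on C3 (ring atoms O, C=O, Cα, C2, C3). The new centre C3 (C8b of 7) is controlled by C2 (C3a of 7) through the tether, because a γ-lactone annulated to the five-membered ring B is only accessible as the cis isomer, so removal of either C3 hydrogen leads to the (3aR,8bR) product. Site selectivity rests on C3–H2 being the sole benzylic C–H (the acetyl carbon bears none), and the chemoselectivity needed, capture of the cation before loss of the C2 proton to a benzofuran, rests on a unimolecular closure by a carboxylate held three atoms away competing against a bimolecular deprotonation by a hindered, dilute base. The buffer keeps the medium from turning acidic, which would re-ionise the benzylic lactone, and 7, now acyloxylated at C3, is harder to oxidise than 6, so the charge is cut off close to the theoretical value.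

Step 5
Reactants: 7 (3aR,8bR)-7-acetyl-3-methylidene-3a,8b-dihydrofuro[3,2-b][1]benzofuran-2(3H)-one
Product: 8 2-[(2R,3R)-5-acetyl-3-hydroxy-2,3-dihydro-1-benzofuran-2-yl]-N-methoxy-N-methylprop-2-enamide
Conditions: MeNHOMe·HCl (3 equiv) and AlMe3 (3 equiv) premixed, CH2Cl2, 0 °C, 30 min; then 7, −20 to 0 °C; aq. potassium sodium tartrate work-up; crude product used at once
Reagents that add atoms: N,O-dimethylhydroxylamine hydrochloride CNOC.Cl
Why: In this Weinreb aminolysis of a lactone the hard, aluminium-bound amide attacks the lactone carbonyl rather than the exocyclic methylene or the aryl ketone (no free AlMe3 or free amine is left after premixing), no bond to C2 or C3 is broken so both centres are kept, and exactly one hydroxyl is revealed.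

Step 6
Reactants: 8 2-[(2R,3R)-5-acetyl-3-hydroxy-2,3-dihydro-1-benzofuran-2-yl]-N-methoxy-N-methylprop-2-enamide; 9 3-methylbutanoic anhydride
Product: 10 (2R,3R)-5-acetyl-2-{3-[methoxy(methyl)amino]-3-oxoprop-1-en-2-yl}-2,3-dihydro-1-benzofuran-3-yl 3-methylbutanoate
Conditions: 9 (1.5 equiv), Et3N (2 equiv), 4-(dimethylamino)pyridine (10 mol %), CH2Cl2, 0 °C
Reagents that add atoms: none
Why: DMAP-catalysed acyl transfer to the only free hydroxyl is faster than relactonisation, it acylates at oxygen so the C3–O bond and its configuration are retained, and the weak base at 0 °C does not trigger anti elimination across C2–C3.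

Step 7
Reactants: 10 (2R,3R)-5-acetyl-2-{3-[methoxy(methyl)amino]-3-oxoprop-1-en-2-yl}-2,3-dihydro-1-benzofuran-3-yl 3-methylbutanoate
Product: 11 (2R,3R)-5-[(1S)-1-hydroxyethyl]-2-{3-[methoxy(methyl)amino]-3-oxoprop-1-en-2-yl}-2,3-dihydro-1-benzofuran-3-yl 3-methylbutanoate
Conditions: (R)-2-methyl-CBS-oxazaborolidine [(3aR)-1-methyl-3,3-diphenyltetrahydro-1H,3H-pyrrolo[1,2-c][1,3,2]oxazaborole, 20 mol %], BH3·SMe2 (0.8 equiv), slow addition of 10, THF, −20 °C; MeOH quench
Reagents that add atoms: none
Why: In the Corey–Bakshi–Shibata reduction the (R)-catalyst binds borane and the ketone with aryl as the large and methyl as the small group and delivers hydride to the Re face, giving the (S)-carbinol under catalyst control, while the ester, the Weinreb amide and the electron-poor alkene react far more slowly with borane at this temperature.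

Step 8
Reactants: 11 (2R,3R)-5-[(1S)-1-hydroxyethyl]-2-{3-[methoxy(methyl)amino]-3-oxoprop-1-en-2-yl}-2,3-dihydro-1-benzofuran-3-yl 3-methylbutanoate; 12 3-methylbut-2-enoic acid
Product: 13 (1S)-1-[(2R,3R)-2-{3-[methoxy(methyl)amino]-3-oxoprop-1-en-2-yl}-3-(3-methylbutanoyloxy)-2,3-dihydro-1-benzofuran-5-yl]ethyl 3-methylbut-2-enoate
Conditions: 12 (1.5 equiv), N,N'-diisopropylcarbodiimide (1.5 equiv), 4-(dimethylamino)pyridine (20 mol %), CH2Cl2, 0 °C to rt
Reagents that add atoms: none
Why: Steglich esterification acylates the carbinol oxygen without breaking its C–O bond, so the (S) centre is retained under non-acidic conditions, and starting from the free acid rather than the acid chloride avoids the vinylketene pathway that deconjugates the senecioyl group.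

Step 9
Reactants: 13 (1S)-1-[(2R,3R)-2-{3-[methoxy(methyl)amino]-3-oxoprop-1-en-2-yl}-3-(3-methylbutanoyloxy)-2,3-dihydro-1-benzofuran-5-yl]ethyl 3-methylbut-2-enoate
Product: 14 (1S)-1-[(2R,3R)-3-(3-methylbutanoyloxy)-2-(3-oxoprop-1-en-2-yl)-2,3-dihydro-1-benzofuran-5-yl]ethyl 3-methylbut-2-enoate (CNP0325942.1)
Conditions: Cp2Zr(H)Cl (1.6 equiv), THF, rt, 20 min; then H2O, filtration through SiO2
Reagents that add atoms: none
Why: Reduction of a tertiary amide to the aldehyde with Cp2Zr(H)Cl proceeds by fast 1,2-hydride delivery to the zirconium-bound amide carbonyl and releases the aldehyde only on work-up, whereas esters and substituted conjugated alkenes react much more slowly, and no stereocentre is involved.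

Compound list
1 | 1-(3-bromo-4-hydroxyphenyl)ethan-1-one | CC(=O)c1ccc(O)c(Br)c1 | starting material
2 | isoprene (2-methylbuta-1,3-diene) | C=CC(C)=C | starting material
3 | (S)-tremetone, 1-[(2S)-2-(prop-1-en-2-yl)-2,3-dihydro-1-benzofuran-5-yl]ethan-1-one | C=C(C)[C@H]1Oc2ccc(C(C)=O)cc2C1 | intermediate
4 | 1-[(2S)-2-(3-hydroxyprop-1-en-2-yl)-2,3-dihydro-1-benzofuran-5-yl]ethan-1-one | C=C(CO)[C@H]1Oc2ccc(C(C)=O)cc2C1 | intermediate
5 | 2-[(2S)-5-acetyl-2,3-dihydro-1-benzofuran-2-yl]prop-2-enal (enal, not isolated) | C=C(C=O)[C@H]1Oc2ccc(C(C)=O)cc2C1 | intermediate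
6 | 2-[(2S)-5-acetyl-2,3-dihydro-1-benzofuran-2-yl]prop-2-enoic acid | C=C(C(=O)O)[C@H]1Oc2ccc(C(C)=O)cc2C1 | intermediate
7 | (3aR,8bR)-7-acetyl-3-methylidene-3a,8b-dihydrofuro[3,2-b][1]benzofuran-2(3H)-one | C=C1C(=O)O[C@@H]2c3cc(C(C)=O)ccc3O[C@H]12 | intermediate
8 | 2-[(2R,3R)-5-acetyl-3-hydroxy-2,3-dihydro-1-benzofuran-2-yl]-N-methoxy-N-methylprop-2-enamide | C=C(C(=O)N(C)OC)[C@H]1Oc2ccc(C(C)=O)cc2[C@H]1O | intermediate
9 | 3-methylbutanoic anhydride | CC(C)CC(=O)OC(=O)CC(C)C | starting material
10 | (2R,3R)-5-acetyl-2-{3-[methoxy(methyl)amino]-3-oxoprop-1-en-2-yl}-2,3-dihydro-1-benzofuran-3-yl 3-methylbutanoate | C=C(C(=O)N(C)OC)[C@H]1Oc2ccc(C(C)=O)cc2[C@H]1OC(=O)CC(C)C | intermediate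
11 | (2R,3R)-5-[(1S)-1-hydroxyethyl]-2-{3-[methoxy(methyl)amino]-3-oxoprop-1-en-2-yl}-2,3-dihydro-1-benzofuran-3-yl 3-methylbutanoate | C=C(C(=O)N(C)OC)[C@H]1Oc2ccc([C@H](C)O)cc2[C@H]1OC(=O)CC(C)C | intermediate
12 | 3-methylbut-2-enoic acid | CC(C)=CC(=O)O | starting material
13 | (1S)-1-[(2R,3R)-2-{3-[methoxy(methyl)amino]-3-oxoprop-1-en-2-yl}-3-(3-methylbutanoyloxy)-2,3-dihydro-1-benzofuran-5-yl]ethyl 3-methylbut-2-enoate | C=C(C(=O)N(C)OC)[C@H]1Oc2ccc([C@H](C)OC(=O)C=C(C)C)cc2[C@H]1OC(=O)CC(C)C | intermediate
14 | (1S)-1-[(2R,3R)-3-(3-methylbutanoyloxy)-2-(3-oxoprop-1-en-2-yl)-2,3-dihydro-1-benzofuran-5-yl]ethyl 3-methylbut-2-enoate | C=C(C=O)[C@H]1Oc2ccc([C@H](C)OC(=O)C=C(C)C)cc2[C@H]1OC(=O)CC(C)C | target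

Total step count: 9. Longest linear sequence: 9 (steps 1 to 9; 9 and 12 are bought).

Steps most likely to fail

1. Step 4. The C3 cation may lose the C2 proton, or the lactone may re-ionise, so that ring B aromatises. The easily oxidised aromatised material then consumes charge and fouls the anode. Collidine may also attack C3, and the carboxyl radical may decarboxylate. The fallback sets out from 6 and comes back at 7, and it replaces electron transfer by atom transfer followed by ionisation. Wohl–Ziegler bromination (N-bromosuccinimide, AIBN cat., PhCF3, 80 °C) places bromine on the only benzylic carbon and should give 2-[(2R)-5-acetyl-3-bromo-2,3-dihydro-1-benzofuran-2-yl]prop-2-enoic acid F1 as both C3 epimers. This crude material is treated with Ag2CO3 in CH2Cl2 at −20 °C, which pulls off bromide while the carboxylate closes. Both epimers converge on 7, because only the cis-fused lactone can form.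

2. Step 5. The amine may add to the exocyclic methylene, and the enolate so formed can expel the aryloxide from C2. Aluminium may assist ionisation of the benzylic C3–O bond with aromatisation, and the hydroxy amide may relactonise on isolation. The fallback sets out from 7 and comes back at 8, and it opens the lactone with hydroxide and blocks the hydroxyl before the acid is activated.
   - LiOH (1.1 equiv), THF/H2O, 0 °C should give lithium 2-[(2R,3R)-5-acetyl-3-hydroxy-2,3-dihydro-1-benzofuran-2-yl]prop-2-enoate F2, which is dried without acidification.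
   - Et3SiCl and imidazole in DMF should give triethylsilyl 2-[(2R,3R)-5-acetyl-3-(triethylsilyloxy)-2,3-dihydro-1-benzofuran-2-yl]prop-2-enoate F3.
   - Brief K2CO3 in aqueous MeOH cleaves only the silyl ester, to 2-[(2R,3R)-5-acetyl-3-(triethylsilyloxy)-2,3-dihydro-1-benzofuran-2-yl]prop-2-enoic acid F4.
   - Carbodiimide coupling (MeNHOMe·HCl, EDC·HCl, N-methylmorpholine, CH2Cl2, 0 °C) should give 2-[(2R,3R)-5-acetyl-3-(triethylsilyloxy)-2,3-dihydro-1-benzofuran-2-yl]-N-methoxy-N-methylprop-2-enamide F5.
   - HF·pyridine in THF at 0 °C releases 8, which goes straight into step 6.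

3. Step 9. Hydride may transfer to the conjugated senecioate, zirconium may assist ionisation of the para-alkoxybenzylic ester, or the freed enal may be over-reduced. The fallback sets out from 11 and comes back at 14, and it changes the order of events so that the senecioate never meets a hydride. With i-Bu2AlH (2.2 equiv) in THF at −78 °C, the first equivalent turns the side-chain hydroxyl into its aluminium alkoxide. The second reduces the Weinreb amide through its chelated adduct, and should give (2R,3R)-5-[(1S)-1-hydroxyethyl]-2-(3-oxoprop-1-en-2-yl)-2,3-dihydro-1-benzofuran-3-yl 3-methylbutanoate F6. Steglich esterification of F6 with 12 (N,N'-diisopropylcarbodiimide, 4-(dimethylamino)pyridine in the smallest workable amount, CH2Cl2, 0 °C) then closes the synthesis at 14.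

Further compounds
F1 | step 4 | 2-[(2R)-5-acetyl-3-bromo-2,3-dihydro-1-benzofuran-2-yl]prop-2-enoic acid (both C3 epimers) | C=C(C(=O)O)[C@H]1Oc2ccc(C(C)=O)cc2C1Br
F2 | step 5 | lithium 2-[(2R,3R)-5-acetyl-3-hydroxy-2,3-dihydro-1-benzofuran-2-yl]prop-2-enoate | [Li+].C=C(C(=O)[O-])[C@H]1Oc2ccc(C(C)=O)cc2[C@H]1O
F3 | step 5 | triethylsilyl 2-[(2R,3R)-5-acetyl-3-(triethylsilyloxy)-2,3-dihydro-1-benzofuran-2-yl]prop-2-enoate | C=C(C(=O)O[Si](CC)(CC)CC)[C@H]1Oc2ccc(C(C)=O)cc2[C@H]1O[Si](CC)(CC)CC
F4 | step 5 | 2-[(2R,3R)-5-acetyl-3-(triethylsilyloxy)-2,3-dihydro-1-benzofuran-2-yl]prop-2-enoic acid | C=C(C(=O)O)[C@H]1Oc2ccc(C(C)=O)cc2[C@H]1O[Si](CC)(CC)CC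
F5 | step 5 | 2-[(2R,3R)-5-acetyl-3-(triethylsilyloxy)-2,3-dihydro-1-benzofuran-2-yl]-N-methoxy-N-methylprop-2-enamide | C=C(C(=O)N(C)OC)[C@H]1Oc2ccc(C(C)=O)cc2[C@H]1O[Si](CC)(CC)CC
F6 | step 9 | (2R,3R)-5-[(1S)-1-hydroxyethyl]-2-(3-oxoprop-1-en-2-yl)-2,3-dihydro-1-benzofuran-3-yl 3-methylbutanoate | C=C(C=O)[C@H]1Oc2ccc([C@H](C)O)cc2[C@H]1OC(=O)CC(C)C
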